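The target is cut at the pyrrole N–CH2 bond into a 3,4-bis(quinolin-5-yl)pyrrole and an N-(3-chloropropyl)azecane. The azecane plan rests on one feature. N-1, C-2 and C-3 with its methyl group are a reduced N-propionyl unit, C-4 to C-6 are an allyl unit, and C-6 to C-10 plus N-1 are a piperidine. Acylating (S)-1-(3-benzyloxypropyl)-2-vinylpiperidine with propionyl fluoride therefore triggers a zwitterionic aza-Claisen shift. In one operation it forms the N-1–C-2 and C-3–C-4 bonds, breaks N-1–C-6, enlarges the six-membered ring to the ten-membered lactam, and sets the only stereocentre (C-3) by chirality transfer from L-pipecolic acid.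

Key step: step 6

Assumption: the alkene plane of the E-configured ten-membered lactam from the key step is taken to flip readily at room temperature, so this lactam is drawn with C-3 as its only stereocentre; conformers that might persist would converge on hydrogenation.

Step 1
Reactants: 1 (S)-1-(tert-butoxycarbonyl)piperidine-2-carboxylic acid
Product: 3 tert-butyl (S)-2-[methoxy(methyl)carbamoyl]piperidine-1-carboxylate, via acylimidazole 2 (not isolated)
Conditions: 1,1'-carbonyldiimidazole (1.1 equiv), CH2Cl2, 0 °C to rt; then MeNH(OMe)·HCl (1.2 equiv), rt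
Reagents that add atoms: N,O-dimethylhydroxylamine hydrochloride CNOC.Cl; 1,1'-carbonyldiimidazole O=C(n1ccnc1)n1ccnc1 (imidazolyl group of 2 only)
Why: Acylimidazole activation followed by aminolysis is a standard Weinreb amide synthesis, and the urethane-protected α-stereocentre is not prone to oxazolone racemisation, all the more so because no external base is present.

Step 2
Reactants: 3 tert-butyl (S)-2-[methoxy(methyl)carbamoyl]piperidine-1-carboxylate
Product: 4 tert-butyl (S)-2-formylpiperidine-1-carboxylate
Conditions: LiAlH4 (1.2 equiv), THF, 0 °C, 30 min; cold aq KHSO4; used the same day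
Reagents that add atoms: none
Why: Hydride reduction of a Weinreb amide stops at the chelated tetrahedral aluminate, which collapses to the aldehyde only on the cold acidic quench, so neither over-reduction nor attack on the carbamate is expected.

Step 3
Reactants: 4 tert-butyl (S)-2-formylpiperidine-1-carboxylate
Product: 5 tert-butyl (S)-2-vinylpiperidine-1-carboxylate
Conditions: Ph3PCH3Br (1.5 equiv), KN(SiMe3)2 (1.4 equiv), THF, 0 °C; then 4, −78 °C to rt
Reagents that add atoms: methyltriphenylphosphonium bromide C[P+](c1ccccc1)(c1ccccc1)c1ccccc1.[Br-]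
Why: In this Wittig methylenation the base is kept in deficit relative to the phosphonium salt, so no free amide base remains to enolise the aldehyde and the (S)-centre should pass unchanged into 5, to be confirmed by chiral chromatography.

Step 4
Reactants: 5 tert-butyl (S)-2-vinylpiperidine-1-carboxylate; 6 benzyl 3-bromopropyl ether
Product: 8 (S)-1-[3-(benzyloxy)propyl]-2-vinylpiperidine, via vinylpiperidinium trifluoroacetate 7 (not isolated)
Conditions: CF3CO2H/CH2Cl2 (1:3), 0 °C to rt, evaporate; then 6 (1.05 equiv), K2CO3 (4 equiv), MeCN, 60 °C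
Reagents that add atoms: trifluoroacetic acid OC(=O)C(F)(F)F (counter-ion of 7 only)
Why: Carbamate acidolysis followed by SN2 N-alkylation with a primary bromide keeps the volatile secondary amine as its salt until carbonate frees it in the alkylation flask, and neither operation touches the allylic stereocentre.

Step 5
Reactants: 9 propionyl chloride
Product: 10 propionyl fluoride
Conditions: spray-dried KF (2.5 equiv), sulfolane, 70 °C, product distilled out under N2 into a cold receiver
Reagents that add atoms: potassium fluoride [K+].[F-]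
Why: This halogen exchange by nucleophilic acyl substitution is driven by the strong C–F bond, by precipitation of KCl and by continuous removal of the low-boiling acyl fluoride, and excess KF also binds any trace of HF that would later destroy AlMe3.

Step 6
Reactants: 8 (S)-1-[3-(benzyloxy)propyl]-2-vinylpiperidine; 10 propionyl fluoride
Product: 13 (3S,5E)-1-[3-(benzyloxy)propyl]-3-methyl-3,4,7,8,9,10-hexahydroazecin-2(1H)-one, via acylammonium fluoride 11 (not isolated), via Z-ammonium enolate 12 (not isolated)
Conditions: AlMe3 (2 M in toluene, 2.5 equiv), powdered dry K2CO3 (5 equiv), 10 (2.5 equiv, slow addition), CH2Cl2, 0 °C to rt; aq potassium sodium tartrate work-up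
Reagents that add atoms: none
Why: AlMe3-activated 10 acylates the tertiary amine of 8 reversibly to 11, carbonate removes an α-proton to give the Z-configured ammonium enolate 12 (methyl cis to oxygen and trans to nitrogen), and a charge-accelerated [3,3] sigmatropic shift then joins the enolate carbon to the vinyl CH2 (new C-3–C-4 bond) while the former piperidine N–C-2 bond breaks and both charges vanish. The closest known reaction type is the zwitterionic aza-Claisen (Bellus–Claisen type) ring expansion of N-alkyl-2-vinylpyrrolidines and N-alkyl-2-vinylpiperidines with ketenes or with acyl fluorides and AlMe3, applied here to a new amine and acyl partner. The ten-membered ring is not closed end to end but arises by four-atom expansion of the piperidine through a six-membered chair transition state fused to it, so neither high dilution nor a templating device is needed. The new C-3 stereocentre is controlled by the (S)-carbon of 8, which selects the chair in which its ring CH2 is pseudo-equatorial (this also fixes the E-alkene), and in that chair the equatorial methyl group of the Z-enolate leaves only the enolate face that gives 3S, the old stereocentre being consumed as it becomes alkene carbon C-6. The step needs Z-enolate geometry, chair over boat and E over Z alkene formation, because a chair leading to the Z-alkene or a boat leading to the E-alkene would give 3R; the first is secured by the clash of an E-enolate methyl group with the quaternary nitrogen, the others by the equatorial preference of the allylic ring carbon and by reversible acylation that funnels material through the lowest transition state, and any Z-lactam is a separable isomer that is removed by chromatography before the enantiomeric purity of 13 is checked on a chiral column. Aluminium-bound fluoride is a non-nucleophilic counter-ion and the N-chain is primary and neither allylic nor benzylic, which together suppress von Braun-type dealkylation of 11, while the surplus of AlMe3 allows for its coordination to the ether oxygen.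

Step 7
Reactants: 13 (3S,5E)-1-[3-(benzyloxy)propyl]-3-methyl-3,4,7,8,9,10-hexahydroazecin-2(1H)-one
Product: 15 (S)-1-(3-hydroxypropyl)-3-methylazecan-2-one, via saturated benzyl ether 14 (not isolated)
Conditions: H2 (4 bar), Pd(OH)2/C, EtOH, rt
Reagents that add atoms: none
Why: Heterogeneous hydrogenation under pressure should saturate the strained E-alkene before it can migrate toward C-3 and then hydrogenolyse the benzyl ether, while the neutral lactam does not poison the catalyst and the stereocentre is not involved.

Step 8
Reactants: 15 (S)-1-(3-hydroxypropyl)-3-methylazecan-2-one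
Product: 16 (S)-3-(3-methylazecan-1-yl)propan-1-ol
Conditions: AlH3 (from LiAlH4 and AlCl3, 3:1, 3 equiv), THF, 0 °C to rt; aq NaOH work-up
Reagents that add atoms: none
Why: Alane reduction of a tertiary lactam runs through the iminium ion to the amine without C–N cleavage, and because the reagent is Lewis acidic rather than basic the α-stereocentre should not epimerise, the free hydroxyl merely consuming one hydride.

Step 9
Reactants: 16 (S)-3-(3-methylazecan-1-yl)propan-1-ol
Product: 17 (S)-1-(3-chloropropyl)-3-methylazecane hydrochloride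
Conditions: SOCl2 (2 equiv), CHCl3, 0 °C to reflux; evaporate, triturate with Et2O
Reagents that add atoms: thionyl chloride O=S(Cl)Cl
Why: Chlorodehydroxylation through the chlorosulfite (SN2 by chloride) takes place on the N-protonated amino alcohol, so the product is obtained directly as a storable salt that cannot cyclise to an azetidinium ion.

Step 10
Reactants: 18 2,3-dimethoxyaniline
Product: 20 7,8-dimethoxyquinoline, via dihydroquinoline 19 (not isolated)
Conditions: glycerol (3 equiv), sodium 3-nitrobenzenesulfonate (0.6 equiv), FeSO4 (cat), aq H2SO4 (75 %), 135 °C; NaOH work-up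
Reagents that add atoms: glycerol OCC(O)CO
Why: In this Skraup quinoline synthesis acrolein generated from glycerol adds to the aniline nitrogen, ring closure can occur only at the single free ortho position, and the water-soluble nitroarene dehydrogenates 19 in a controlled way.

Step 11
Reactants: 20 7,8-dimethoxyquinoline
Product: 21 5-bromo-7,8-dimethoxyquinoline
Conditions: NBS (1.05 equiv), MeCN, 0 °C to rt, dark
Reagents that add atoms: N-bromosuccinimide O=C1CCC(=O)N1Br
Why: Electrophilic aromatic bromination is directed to C-5, the α-position of the carbocyclic ring that lies para to the C-8 methoxy group, as is general for 8-alkoxyquinolines, while the pyridine ring stays inert.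

Step 12
Reactants: 21 5-bromo-7,8-dimethoxyquinoline
Product: 22 7,8-dimethoxy-5-(4,4,5,5-tetramethyl-1,3,2-dioxaborolan-2-yl)quinoline
Conditions: B2pin2 (1.2 equiv), PdCl2(dppf) (3 mol %), KOAc (3 equiv), 1,4-dioxane, 90 °C
Reagents that add atoms: bis(pinacolato)diboron CC1(C)OB(OC1(C)C)B1OC(C)(C)C(C)(C)O1
Why: Miyaura borylation of an electron-poor heteroaryl bromide is reliable, and acetate is too weak a base to trigger homocoupling of the boronate formed.

Step 13
Reactants: 23 1-(triisopropylsilyl)pyrrole
Product: 24 3,4-dibromo-1-(triisopropylsilyl)pyrrole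
Conditions: NBS (2.0 equiv), THF, −78 °C to rt
Reagents that add atoms: N-bromosuccinimide O=C1CCC(=O)N1Br
Why: In this electrophilic bromination the bulky N-silyl group shields C-2 and C-5 of the pyrrole, so two equivalents of NBS fill both β-positions.

Step 14
Reactants: 22 7,8-dimethoxy-5-(4,4,5,5-tetramethyl-1,3,2-dioxaborolan-2-yl)quinoline (2.6 equiv); 24 3,4-dibromo-1-(triisopropylsilyl)pyrrole
Product: 26 3,4-bis(7,8-dimethoxyquinolin-5-yl)-1-(triisopropylsilyl)pyrrole, via monoarylated bromopyrrole 25 (not isolated)
Conditions: Pd(OAc)2 (5 mol %), SPhos (2-dicyclohexylphosphino-2',6'-dimethoxybiphenyl, 10 mol %), K3PO4 (5 equiv), 1,4-dioxane/H2O (5:1), 90 °C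
Reagents that add atoms: none
Why: In this twofold Suzuki–Miyaura coupling the bulky electron-rich biarylphosphine speeds oxidative addition of zerovalent palladium into the electron-rich pyrrolyl bromide and reductive elimination in the congested second coupling, while excess boronate offsets protodeboronation.

Step 15
Reactants: 26 3,4-bis(7,8-dimethoxyquinolin-5-yl)-1-(triisopropylsilyl)pyrrole
Product: 27 3,4-bis(7,8-dimethoxyquinolin-5-yl)-1H-pyrrole
Conditions: Bu4NF (1.2 equiv), THF, 0 °C to rt
Reagents that add atoms: none
Why: Fluoride-induced N–Si cleavage is driven by the strong Si–F bond, and nothing else in 26 reacts with fluoride.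

Step 16
Reactants: 27 3,4-bis(7,8-dimethoxyquinolin-5-yl)-1H-pyrrole; 17 (S)-1-(3-chloropropyl)-3-methylazecane hydrochloride
Product: 30 (S)-5,5'-{1-[3-(3-methylazecan-1-yl)propyl]-1H-pyrrole-3,4-diyl}bis(7,8-dimethoxyquinoline), via sodium pyrrolide 28 (not isolated), via free chloropropylamine 29 (not isolated)
Conditions: NaH (2.5 equiv), DMF, 0 °C; then 17 (1.2 equiv), rt to 55 °C
Reagents that add atoms: sodium hydride [Na+].[H-] (sodium of 28 only)
Why: SN2 N-alkylation of a sodium pyrrolide in a dipolar aprotic solvent favours nitrogen over carbon attack, the extra hydride frees amine 29 from its salt, and a transient azetidinium ion from 29 would be opened to the same product.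

Step 17
Reactants: 30 (S)-5,5'-{1-[3-(3-methylazecan-1-yl)propyl]-1H-pyrrole-3,4-diyl}bis(7,8-dimethoxyquinoline)
Product: 32 (S)-5,5'-{1-[3-(3-methylazecan-1-yl)propyl]-1H-pyrrole-3,4-diyl}bis(quinoline-7,8-diol), via trihydrobromide salt 31 (not isolated)
Conditions: BBr3 (14 equiv), CH2Cl2, −78 °C to rt, Ar; MeOH, 0 °C, evaporate (three times); degassed aq NaHCO3 to pH 7–8, Ar
Reagents that add atoms: boron tribromide BrB(Br)Br (bromide of salt 31 only)
Why: Lewis-acid cleavage of aryl methyl ethers with BBr3 is routine for the last-step release of polyphenolic arylpyrrole alkaloids; the excess covers the three basic nitrogens, methanolysis strips boron from the chelating 8-hydroxyquinoline units, exclusion of air prevents oxidation of the catechols, and the remote stereocentre is untouched.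

Compound list
1 | (S)-1-(tert-butoxycarbonyl)piperidine-2-carboxylic acid | CC(C)(C)OC(=O)N1CCCC[C@H]1C(=O)O | starting material
2 | tert-butyl (S)-2-(1H-imidazole-1-carbonyl)piperidine-1-carboxylate (formed in situ) | CC(C)(C)OC(=O)N1CCCC[C@H]1C(=O)n1ccnc1 | intermediate
3 | tert-butyl (S)-2-[methoxy(methyl)carbamoyl]piperidine-1-carboxylate | CC(C)(C)OC(=O)N1CCCC[C@H]1C(=O)N(C)OC | intermediate
4 | tert-butyl (S)-2-formylpiperidine-1-carboxylate | CC(C)(C)OC(=O)N1CCCC[C@H]1C=O | intermediate
5 | tert-butyl (S)-2-vinylpiperidine-1-carboxylate | CC(C)(C)OC(=O)N1CCCC[C@H]1C=C | intermediate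
6 | benzyl 3-bromopropyl ether | BrCCCOCc1ccccc1 | starting material
7 | (S)-2-vinylpiperidinium trifluoroacetate (formed in situ) | C=C[C@@H]1CCCCN1.OC(=O)C(F)(F)F | intermediate
8 | (S)-1-[3-(benzyloxy)propyl]-2-vinylpiperidine | C=C[C@@H]1CCCCN1CCCOCc1ccccc1 | intermediate
9 | propionyl chloride | CCC(=O)Cl | starting material
10 | propionyl fluoride | CCC(=O)F | intermediate
11 | (2S)-1-[3-(benzyloxy)propyl]-1-propionyl-2-vinylpiperidinium fluoride (formed in situ, fluoride held by aluminium, nitrogen epimers interconvert by reversible acylation) | CCC(=O)[N+]1(CCCOCc2ccccc2)CCCC[C@H]1C=C.[F-] | intermediate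
12 | (Z)-1-{(2S)-1-[3-(benzyloxy)propyl]-2-vinylpiperidinium-1-yl}prop-1-en-1-olate (formed in situ) | C/C=C(\[O-])[N+]1(CCCOCc2ccccc2)CCCC[C@H]1C=C | intermediate
13 | (3S,5E)-1-[3-(benzyloxy)propyl]-3-methyl-3,4,7,8,9,10-hexahydroazecin-2(1H)-one | C[C@H]1C/C=C/CCCCN(CCCOCc2ccccc2)C1=O | intermediate
14 | (S)-1-[3-(benzyloxy)propyl]-3-methylazecan-2-one (formed in situ) | C[C@H]1CCCCCCCN(CCCOCc2ccccc2)C1=O | intermediate
15 | (S)-1-(3-hydroxypropyl)-3-methylazecan-2-one | C[C@H]1CCCCCCCN(CCCO)C1=O | intermediate
16 | (S)-3-(3-methylazecan-1-yl)propan-1-ol | C[C@H]1CCCCCCCN(CCCO)C1 | intermediate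
17 | (S)-1-(3-chloropropyl)-3-methylazecane hydrochloride | C[C@H]1CCCCCCCN(CCCCl)C1.Cl | intermediate
18 | 2,3-dimethoxyaniline | COc1cccc(N)c1OC | starting material
19 | 7,8-dimethoxy-1,2-dihydroquinoline (formed in situ) | COc1ccc2C=CCNc2c1OC | intermediate
20 | 7,8-dimethoxyquinoline | COc1ccc2cccnc2c1OC | intermediate
21 | 5-bromo-7,8-dimethoxyquinoline | COc1cc(Br)c2cccnc2c1OC | intermediate
22 | 7,8-dimethoxy-5-(4,4,5,5-tetramethyl-1,3,2-dioxaborolan-2-yl)quinoline | COc1cc(B2OC(C)(C)C(C)(C)O2)c2cccnc2c1OC | intermediate
23 | 1-(triisopropylsilyl)pyrrole | CC(C)[Si](C(C)C)(C(C)C)n1cccc1 | starting material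
24 | 3,4-dibromo-1-(triisopropylsilyl)pyrrole | CC(C)[Si](C(C)C)(C(C)C)n1cc(Br)c(Br)c1 | intermediate
25 | 5-[4-bromo-1-(triisopropylsilyl)pyrrol-3-yl]-7,8-dimethoxyquinoline (formed in situ) | COc1cc(-c2cn([Si](C(C)C)(C(C)C)C(C)C)cc2Br)c2cccnc2c1OC | intermediate
26 | 3,4-bis(7,8-dimethoxyquinolin-5-yl)-1-(triisopropylsilyl)pyrrole | COc1cc(-c2cn([Si](C(C)C)(C(C)C)C(C)C)cc2-c2cc(OC)c(OC)c3ncccc23)c2cccnc2c1OC | intermediate
27 | 3,4-bis(7,8-dimethoxyquinolin-5-yl)-1H-pyrrole | COc1cc(-c2c[nH]cc2-c2cc(OC)c(OC)c3ncccc23)c2cccnc2c1OC | intermediate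
28 | sodium 3,4-bis(7,8-dimethoxyquinolin-5-yl)pyrrol-1-ide (formed in situ) | COc1cc(-c2c[n-]cc2-c2cc(OC)c(OC)c3ncccc23)c2cccnc2c1OC.[Na+] | intermediate
29 | (S)-1-(3-chloropropyl)-3-methylazecane (formed in situ) | C[C@H]1CCCCCCCN(CCCCl)C1 | intermediate
30 | (S)-5,5'-{1-[3-(3-methylazecan-1-yl)propyl]-1H-pyrrole-3,4-diyl}bis(7,8-dimethoxyquinoline) | C[C@H]1CCCCCCCN(CCCn2cc(-c3cc(OC)c(OC)c4ncccc34)c(-c3cc(OC)c(OC)c4ncccc34)c2)C1 | intermediate
31 | trihydrobromide of 32 (crude salt, formed in situ) | C[C@H]1CCCCCCCN(CCCn2cc(-c3cc(O)c(O)c4ncccc34)c(-c3cc(O)c(O)c4ncccc34)c2)C1.Br.Br.Br | intermediate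
32 | (S)-5,5'-{1-[3-(3-methylazecan-1-yl)propyl]-1H-pyrrole-3,4-diyl}bis(quinoline-7,8-diol), CNP0141397.1 | C[C@H]1CCCCCCCN(CCCn2cc(-c3cc(O)c(O)c4ncccc34)c(-c3cc(O)c(O)c4ncccc34)c2)C1 | target

Total step count: 17.
Longest linear sequence: 10 steps (steps 1, 2, 3, 4, 6, 7, 8, 9, 16 and 17, from 1 to 32).

Steps most likely to fail

**Step 6.**
- What may go wrong:
  - sluggish acylation of the hindered tertiary amine;
  - methyl transfer from AlMe3 to the acyl fluoride;
  - dealkylation of the acylammonium ion;
  - leakage through a boat or through a chair that forms the Z-alkene, with loss of enantiomeric purity at C-3.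
- Fallback: the zwitterionic shift is replaced by the known anionic variant, and the N-chain is attached afterwards.
- It sets out from 5, whose carbamate is cleaved as in step 4 to salt 7.
- Schotten–Baumann acylation with propionyl chloride 9 (aq K2CO3, CH2Cl2) gives (S)-1-propionyl-2-vinylpiperidine F1, in which allylic 1,3-strain holds the vinyl group axial.
- LiN(SiMe3)2 in refluxing toluene then sets off the amide-enolate aza-Claisen ring expansion through the same chair topology. This gives the secondary lactam (3S,5E)-3-methyl-3,4,7,8,9,10-hexahydroazecin-2(1H)-one F2.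
- N-alkylation (NaH, DMF, 0 °C) with bromide 6 comes back to the route at 13.

**Step 14.**
- What may go wrong:
  - stalling after the first coupling;
  - hydrodebromination of the hindered intermediate;
  - protodeboronation of the quinolinyl boronate;
  - premature loss of the silyl group.
- Fallback: the polarity of the coupling is reversed.
- It sets out from 24, which is doubly borylated (B2pin2, Pd(OAc)2, XPhos, KOAc, 1,4-dioxane, 100 °C) to 3,4-bis(4,4,5,5-tetramethyl-1,3,2-dioxaborolan-2-yl)-1-(triisopropylsilyl)pyrrole F3.
- Twofold Suzuki coupling of F3 with two equivalents of bromide 21 (PdCl2(dppf), K3PO4, 1,4-dioxane/H2O) comes back to the route at 26. Bromide 21 is electron-poor and therefore more reactive toward oxidative addition.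
- This fallback makes step 12 unnecessary.

**Step 17.**
- What may go wrong:
  - incomplete ether cleavage;
  - retention of boron by the chelating 8-hydroxyquinoline units;
  - acid-induced decay of the α-unsubstituted pyrrole;
  - air oxidation of the catechols during aqueous work-up.
- Fallback: the protecting group is changed so that the last step becomes a neutral hydrogenolysis.
- It sets out from 21, which is demethylated with BBr3 at this robust stage to 5-bromoquinoline-7,8-diol F4.
- O-benzylation (benzyl bromide, K2CO3, DMF) gives 7,8-bis(benzyloxy)-5-bromoquinoline F5.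
- The operations of steps 12, 14, 15 and 16 are then repeated and give in turn:
  - 7,8-bis(benzyloxy)-5-(4,4,5,5-tetramethyl-1,3,2-dioxaborolan-2-yl)quinoline F6;
  - with 24, 3,4-bis[7,8-bis(benzyloxy)quinolin-5-yl]-1-(triisopropylsilyl)pyrrole F7;
  - 3,4-bis[7,8-bis(benzyloxy)quinolin-5-yl]-1H-pyrrole F8;
  - with 17, the tetra-O-benzyl ether of the target F9.
- Hydrogenolysis (H2, 1 bar, Pd/C, degassed MeOH/THF) comes back to the route at 32.

Further compounds
F1 | step 6 | (S)-1-propionyl-2-vinylpiperidine | CCC(=O)N1CCCC[C@H]1C=C
F2 | step 6 | (3S,5E)-3-methyl-3,4,7,8,9,10-hexahydroazecin-2(1H)-one | C[C@H]1C/C=C/CCCCNC1=O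
F3 | step 14 | 3,4-bis(4,4,5,5-tetramethyl-1,3,2-dioxaborolan-2-yl)-1-(triisopropylsilyl)pyrrole | CC(C)[Si](C(C)C)(C(C)C)n1cc(B2OC(C)(C)C(C)(C)O2)c(B2OC(C)(C)C(C)(C)O2)c1
F4 | step 17 | 5-bromoquinoline-7,8-diol | Oc1cc(Br)c2cccnc2c1O
F5 | step 17 | 7,8-bis(benzyloxy)-5-bromoquinoline | Brc1cc(OCc2ccccc2)c(OCc2ccccc2)c2ncccc12
F6 | step 17 | 7,8-bis(benzyloxy)-5-(4,4,5,5-tetramethyl-1,3,2-dioxaborolan-2-yl)quinoline | CC1(C)OB(OC1(C)C)c1cc(OCc2ccccc2)c(OCc2ccccc2)c2ncccc12
F7 | step 17 | 3,4-bis[7,8-bis(benzyloxy)quinolin-5-yl]-1-(triisopropylsilyl)pyrrole | CC(C)[Si](C(C)C)(C(C)C)n1cc(-c2cc(OCc3ccccc3)c(OCc3ccccc3)c3ncccc23)c(-c2cc(OCc3ccccc3)c(OCc3ccccc3)c3ncccc23)c1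
F8 | step 17 | 3,4-bis[7,8-bis(benzyloxy)quinolin-5-yl]-1H-pyrrole | c1[nH]cc(-c2cc(OCc3ccccc3)c(OCc3ccccc3)c3ncccc23)c1-c1cc(OCc2ccccc2)c(OCc2ccccc2)c2ncccc12
F9 | step 17 | (S)-5,5'-{1-[3-(3-methylazecan-1-yl)propyl]-1H-pyrrole-3,4-diyl}bis[7,8-bis(benzyloxy)quinoline] | C[C@H]1CCCCCCCN(CCCn2cc(-c3cc(OCc4ccccc4)c(OCc4ccccc4)c4ncccc34)c(-c3cc(OCc4ccccc4)c(OCc4ccccc4)c4ncccc34)c2)C1
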